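The numbers in the tables are simulated for substances that don't exist; scatter was added.

The alpha flask holds 0.0500 M substrate against 0.100 M partner, so substrate is its limiting reagent, and each product formed uses one partner.

| flask | substrate | partner | free catalyst | time |
|---|---|---|---|---|
| theta | 0.100 M | 0.150 M | 0.00200 M |  |
| delta | 0.100 M | 0.220 M | 0.00200 M |  |
| alpha | 0.0500 M | 0.100 M | 0.00200 M | 61 min |

| run | time / min | [product] / M |
|---|---|---|
| theta run | 10 | 0.0139 |
| theta run | 20 | 0.0229 |
| theta run | 30 | 0.0334 |
| theta run | 41 | 0.0457 |
| theta run | 51 | 0.0535 |
| theta run | 61 | 0.0613 |
| delta run | 10 | 0.0175 |
| delta run | 20 | 0.0351 |
| delta run | 30 | 0.0509 |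
| delta run | 41 | 0.0631 |
| delta run | 51 | 0.0739 |
| delta run | 61 | 0.0812 |

(each reading ± 8 × 10⁻⁴ M)

- apparent order in [partner] of the starting rate, round the charge of the theta run (the rate where two percent of its substrate have turned into product)
- product in the alpha run at 61 min, as a share of the substrate charged

- Overall: substrate + partner -> product, with free catalyst as catalyst.
- Constant volume, constant temperature.
- The analysis sees a species whether free or bound.
- "The second partner" is partner.
- An order is taken over about fifteen percent of the charge, up and down.

Comparing the delta and theta runs at 30 min, I read an order in partner of 1.10, with the scatter of those readings, and I commit to first order in partner. I therefore follow one partner molecule and ask its chance per minute of becoming product: the natural logarithm of partner charged over partner left, divided by the time. At 61 min the theta run gives 0.00861 min⁻¹ and the delta run 0.00755 min⁻¹. The alpha ratio of partner to substrate, 2.00, lies above the theta ratio and below the delta ratio, so I carry their mean, the partner's chance per minute, 0.00808 min⁻¹. By my estimate, 38.9 % of the alpha partner turns over 61 min, which is 77.8 % of its substrate.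

The forecast gives an order of 0.93 and a product of 65 % of the substrate charged, a product share lower than my estimate, and it reads the runs thus: “Substrate therefore looks near-saturating, probably binding the catalyst before partner reacts.”

The flask gives an order of 1.0 and, in the alpha run, a product of 78.1 % of the substrate charged, which is 13 percentage points above the forecast.

    free catalyst + substrate ⇌ catalyst-substrate complex, settled at all times (11.30 L mol⁻¹)
    catalyst-substrate complex + partner → product + free catalyst + by-product (42.72 L mol⁻¹ min⁻¹)
    free catalyst + product ⇌ catalyst-product complex, settled at all times (34.50 L mol⁻¹)
    catalyst-substrate complex + substrate ⇌ doubly bound catalyst, settled at all times (87.50 L mol⁻¹)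

Read back from its result, the alpha run has a partner's chance per minute of 0.00812 min⁻¹. The main reason that product in the alpha run at 61 min stands short of the substrate charge is the binding of free catalyst and product into catalyst-product complex, which holds part of the catalyst away from the path through catalyst-substrate complex. The alpha run with that binding removed proves it: its chance rises to 0.00995 min⁻¹, and its product reaches 91.0 % of the substrate charged, 13 points more.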